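**The clock.** If a flask lags and then runs faster the more catalyst is charged, we stop asking for a rate and ask for a clock.

| setting | Thursday's | Wednesday's | Tuesday's | dawn | noon | dusk | autumn |
|---|---|---|---|---|---|---|---|
| substrate | 0.10 M | 0.10 M | 0.27 M | 0.40 M | 0.10 M | 0.10 M | 0.40 M |
| other conformer | 0.10 equiv | 0.10 equiv | 0.10 equiv | 0.100 equiv | 0.100 equiv | 0.100 equiv | 0.100 equiv |
| precatalyst | 0.36 mol% | 0.87 mol% | 0.78 mol% | 0.78 mol% | 0.78 mol% | 0.25 mol% | 0.25 mol% |
| remark | run made earlier | run made earlier | run made earlier |  |  |  |  |
| time |  |  |  | 12 min | 12 min | 12 min | 12 min |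

| run | time / min | target / % |
|---|---|---|
| Thursday's | 2.00 | 2.8 |
| Thursday's | 4.00 | 14.6 |
| Thursday's | 6.00 | 23.4 |
| Thursday's | 8.00 | 36.8 |
| Wednesday's | 1.00 | 2.0 |
| Wednesday's | 3.00 | 16.0 |
| Wednesday's | 5.00 | 36.3 |
| Wednesday's | 8.00 | 57.8 |
| Tuesday's | 0.667 | 1.8 |
| Tuesday's | 1.50 | 10.0 |
| Tuesday's | 4.00 | 49.9 |
| Tuesday's | 8.00 | 59.2 |

(standard deviation of a reading: 1 percentage point)

- all flasks from highest to lowest amount of target, in percent of the substrate and other conformer together charged, at 12 min (dawn / noon / dusk / autumn)
- the amount of target, in percent of the substrate and other conformer together charged of the flask you put first, at 12 min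
- the amount of target, in percent of the substrate and other conformer together charged of the flask you put last, at 12 min

- in a conversion other conformer counts as not yet reacted

**The dose.** The slow starts suggest a catalyst that grows with time, so we try substrate concentration times loading times time squared. Counted in units of Wednesday's last reading, this gives Thursday's run 0.414 at 8.00 min, where it reads 36.8%. Wednesday's run has 0.391 at 5.00 min and reads 36.3%. Two flasks, one point on one curve. At 12 min noon stands at 2.02 of this dose.

**First way.** We work with the fraction left. Thursday's last reading puts 63.2% outside the target, which gives a logarithmic fall of 1.11 per unit dose, pseudo-first-order on this clock. On this line noon comes to 89.3%.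

**Second way.** We simply look noon up. Its dose lies between Wednesday's last reading, at dose 1 with 57.8%, and Tuesday's last, at 2.42 with 59.2%.

**Which cheats.** The first way does. For Tuesday's last reading it gives 93.2%, far more than the 59.2% seen, so we suppose that part of what is made is not kept.

**Kept share.** A second fraction left repairs it: reading over made is 0.863 for Wednesday's last reading and 0.635 for Tuesday's, a logarithmic fall of 0.215 per unit dose. Noon becomes 61.9%, near the lookup, but this line was drawn through the same two readings, so that nearness is no check. Tuesday's reading at 4.00 min, used by neither line, comes out at 45.9% against 49.9%. Autumn gets 57.8% and dusk 47.6%. Dawn's dose of 8.07 lies beyond the readings, so its 18.8% is an extrapolation. We put noon first, then autumn and dusk, and dawn last.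

**The forecast.** It says noon > dawn > autumn > dusk, with 68% first and 38% last, on this ground: “Catalyst death appears to worsen with absolute concentration, perhaps bimolecular.” It puts dusk last, where we put dawn.

**The result.** The flasks give noon > autumn > dusk > dawn.

    precatalyst → catalyst (k = 7.70 × 10⁻⁴ s⁻¹)
    substrate ⇌ other conformer (K = 0.250, k = 3.90 × 10⁻⁴ s⁻¹)
    target + catalyst ⇌ isomer of the product B + catalyst, rate k3*[catalyst]*[target] forward; the back reaction follows from the equilibrium constant (K = 29.0, k = 2.70 M⁻¹ s⁻¹)
    substrate + catalyst → catalyst + target (k = 21.0 M⁻¹ s⁻¹)
    catalyst + other conformer → catalyst + isomer of the product A (k = 100 M⁻¹ s⁻¹)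

Noon reaches 60.4% against our 61.9%, and dawn 25.1% against our 18.8%. Dawn held 62.5% target at 6.00 min, and at 12.0 min it holds 61.0% isomer of the product B. A noon flask with 3.1 mol% precatalyst has a dose of 8.02, beside dawn's 8.07, and at 12.0 min it holds 25.3% target and 60.8% isomer of the product B.

The runs were computed from invented constants; scatter was added.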